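The cyclohexene ring and the cis C1/C6 oxygen centres (target numbering, C1 = OMe carbon) come from (−)-shikimic acid. The route rests on disconnecting the C4–O and C5–O bonds together to a C4=C5 alkene. One OsO4-catalysed cis-dihydroxylation of a cyclohexa-2,4-diene-3-carboxylate forms both bonds and sets C4 and C5. It exploits the feature that the cis C4-O/C5-O pair of the ring lies anti to the cis C1-OMe/C6-O pair: those two oxygens shield one face of the diene, and the C3 ester deactivates C2=C3. The precursor is the methyl dienoate carrying C1-OMe and C6-OTBS, reached from shikimate by Mitsunobu epoxide closure, O-methylation, selenolate opening and selenoxide elimination, which erases the shikimate C5 centre.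

Key step: step 7

Remark: every compound keeps the ring numbering of the target (C1 carries OMe, C2=C3, C7 is the exocyclic carbon on C3, then C4, C5, C6); α is the ring face that carries the C1 and C6 oxygens, β the opposite face.

Step 1
Reactants: 1 (−)-shikimic acid
Product: 2 methyl shikimate
Conditions: MeOH, (+)-10-camphorsulfonic acid (5 mol %), reflux
Reagents that add atoms: methanol, CO
Why: Fischer esterification in a large excess of methanol should convert the acid into the methyl ester without touching the three carbinol centres.

Step 2
Reactants: 2 methyl shikimate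
Product: 4 hydroxy epoxide, methyl (1S,5R,6R)-5-hydroxy-7-oxabicyclo[4.1.0]hept-3-ene-3-carboxylate (α C5,C6-epoxide, free α C1-OH), via C5 alkoxyphosphonium salt 3 (not isolated)
Conditions: PPh3 (1.1 equiv), DIAD (1.1 equiv), THF, 0 °C → rt
Reagents that add atoms: none
Why: Mitsunobu cyclodehydration of the trans C5,C6-diol: the C5 alkoxyphosphonium ion has a trans neighbouring oxygen, so the C6 oxygen displaces it intramolecularly (SN2), which inverts C5, keeps the oxygens on C6 and C1 in place and closes the epoxide on the α face, cis to the untouched allylic C1-OH.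

Step 3
Reactants: 4 hydroxy epoxide
Product: 5 methoxy epoxide, methyl (1S,5R,6S)-5-methoxy-7-oxabicyclo[4.1.0]hept-3-ene-3-carboxylate
Conditions: MeI (excess), Ag2O, 4 Å molecular sieves, MeCN, rt → 40 °C, dark
Reagents that add atoms: iodomethane, CI
Why: Purdie methylation should alkylate the single free hydroxyl without strong base, so the epoxide and the enoate (prone to base-induced elimination and aromatisation) survive, and because the epoxide is cis to the C1 oxygen no Payne rearrangement can scramble C1 or C6.

Step 4
Reactants: 5 methoxy epoxide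
Product: 6 hydroxy selenide (C1-OMe α, C6-OH α, C5-SePh β, methyl ester on C3)
Conditions: (PhSe)2 (0.6 equiv), NaBH4 (1.2 equiv), MeOH–THF, 0 °C → rt
Reagents that add atoms: diphenyl diselenide, c1ccc(cc1)[Se][Se]c1ccccc1
Why: The soft, weakly basic selenolate should open the epoxide by SN2 attack at C5, the carbon remote from the inductively deactivating C1-OMe and the one that leads to the trans-diaxial product, which places SePh on the β face of C5 with inversion and leaves the α C6-OH; nitrogen nucleophiles are known to open 1-alkoxy-5,6-epoxides of this type at the same carbon, and methanol as solvent avoids transesterification.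

Step 5
Reactants: 6 hydroxy selenide
Product: 7 silyl ether selenide (C6-OTBS α, C5-SePh β, C1-OMe α)
Conditions: TBSOTf (1.3 equiv), 2,6-lutidine, CH2Cl2, −78 → 0 °C
Reagents that add atoms: tert-butyldimethylsilyl trifluoromethanesulfonate, CC(C)(C)[Si](C)(C)OS(=O)(=O)C(F)(F)F
Why: Silyl triflate with a hindered pyridine base should silylate the hindered secondary C6-OH at low temperature without disturbing the selenide, giving an ether that later tolerates oxidation, osmylation, hydride and acylation and adds bulk to the α face.

Step 6
Reactants: 7 silyl ether selenide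
Product: 9 dienoate (methyl ester on C3, C2=C3 and C4=C5, C1-OMe α, C6-OTBS α), via selenoxide 8 (not isolated)
Conditions: 30% aq. H2O2 (2.5 equiv), pyridine, CH2Cl2, 0 °C → rt
Reagents that add atoms: none
Why: Chemoselective oxidation at selenium gives the selenoxide, which should undergo thermal syn-elimination with the β hydrogen on C4 (allylic, leading to a conjugated diene) and not with the hydrogen on the oxygen-bearing C6, the usual regiochemical preference of β-oxygenated selenoxides, so that the C4=C5 alkene forms and the stereocentre at C5 disappears, while pyridine keeps the medium free of acid that would aromatise the dienoate.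

Step 7
Reactants: 9 dienoate
Product: 11 diol ester (C4-OH β, C5-OH β, C6-OTBS α, C1-OMe α, methyl ester on C3), via cyclic osmate ester 10 (not isolated)
Conditions: OsO4 (2 mol %), NMO (1.3 equiv), acetone–H2O, 0 °C → rt
Reagents that add atoms: osmium tetroxide, O=[Os](=O)(=O)=O; N-methylmorpholine N-oxide, C[N+]1([O-])CCOCC1; water, O
Why: Octavalent OsO4 adds to the C4=C5 alkene in a concerted, suprafacial [3+2] cycloaddition to give the hexavalent osmium diolate 10, which NMO reoxidises and water hydrolyses to the cis-diol while the catalyst turns over. The closest known reaction type is the OsO4/NMO dihydroxylation of shikimate-derived 3,4-dioxygenated cyclohexa-1,5-diene-1-carboxylates, which takes place at the alkene that does not carry the ester and anti to the allylic oxygens. No ring of the product is closed; the five-membered osmate chelate is transient. Both new stereocentres (C4 and C5) arise in the same suprafacial event, so they are cis to each other, and their face is dictated by the allylic C6-OTBS group, reinforced by the C1-OMe on the same α face, which leaves only the β face open (anti-to-allylic-oxygen rule of osmylation). The site selectivity needed, C4=C5 over C2=C3, is secured by the ester on C3, which makes C2=C3 trisubstituted and electron-poor, whereas C4=C5 is disubstituted and only cross-conjugated; a small excess of NMO and low temperature guard against a second osmylation.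

Step 8
Reactants: 11 diol ester
Product: 13 triol (C4-OH β, C5-OH β, C7-OH, C6-OTBS α, C1-OMe α), via enal 12 (not isolated)
Conditions: iBu2AlH (5 equiv), CH2Cl2, −78 → −30 °C
Reagents that add atoms: none
Why: Excess iBu2AlH should first convert the two hydroxyls into aluminium alkoxides and then reduce the conjugated ester in the 1,2-sense through the enal to the allylic primary alcohol, leaving the alkene, the silyl ether, the methyl ether and all four stereocentres untouched.

Step 9
Reactants: 13 triol; 14 benzoyl chloride
Product: 15 C7 monobenzoate (C4-OH and C5-OH free, C6-OTBS)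
Conditions: BzCl (1.05 equiv), 2,4,6-collidine, CH2Cl2, −78 → −30 °C
Reagents that add atoms: benzoyl chloride (compound 14), O=C(Cl)c1ccccc1
Why: Kinetically controlled acylation: with a weak hindered base at low temperature the unhindered primary allylic C7-OH should be benzoylated far faster than the secondary C4-OH and C5-OH, which are flanked by ring substituents.

Step 10
Reactants: 15 C7 monobenzoate; 14 benzoyl chloride
Product: 17 C5,C7-dibenzoate (C4-OH free, C6-OTBS), via borinate complex 16 (not isolated)
Conditions: Ph2BOCH2CH2NH2 (2-aminoethyl diphenylborinate, 10 mol %), BzCl (1.2 equiv), iPr2NEt (1.5 equiv), MeCN, rt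
Reagents that add atoms: benzoyl chloride (compound 14), O=C(Cl)c1ccccc1
Why: Borinic acid-catalysed regioselective monoacylation of a cis-1,2-diol: the catalyst binds the cis C4,C5-diol reversibly as the tetracoordinate borinate 16, whose equatorial oxygen on C5 is more exposed and more nucleophilic than the pseudoaxial allylic oxygen on C4 (held pseudoaxial by allylic strain with the C3 substituent) and should be acylated at room temperature, conditions too mild for benzoyl or silyl migration.

Step 11
Reactants: 17 C5,C7-dibenzoate
Product: 18 target, [(3R,4R,5R,6R)-5-(benzoyloxy)-4,6-dihydroxy-3-methoxycyclohex-1-en-1-yl]methyl benzoate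
Conditions: HF·pyridine, pyridine–THF, 0 °C → rt
Reagents that add atoms: none
Why: Fluoride should cleave the Si–O bond under buffered, weakly acidic conditions in which benzoates neither hydrolyse nor migrate between the neighbouring C4, C5 and C6 oxygens, so the C6-OH is released with every stereocentre intact.

Compound list
1 | (−)-shikimic acid, (3R,4S,5R)-3,4,5-trihydroxycyclohex-1-ene-1-carboxylic acid | OC(=O)C1=C[C@@H](O)[C@@H](O)[C@H](O)C1 | starting material
2 | methyl shikimate, methyl (3R,4S,5R)-3,4,5-trihydroxycyclohex-1-ene-1-carboxylate | COC(=O)C1=C[C@@H](O)[C@@H](O)[C@H](O)C1 | intermediate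
3 | C5 alkoxyphosphonium salt of 2 (C5-O-PPh3 cation, DIAD-derived hydrazide anion) | COC(=O)C1=C[C@@H](O)[C@@H](O)[C@H](O[P+](c2ccccc2)(c2ccccc2)c2ccccc2)C1.CC(C)OC(=O)N[N-]C(=O)OC(C)C | intermediate (not isolated)
4 | hydroxy epoxide, methyl (1S,5R,6R)-5-hydroxy-7-oxabicyclo[4.1.0]hept-3-ene-3-carboxylate | COC(=O)C1=C[C@@H](O)[C@H]2O[C@H]2C1 | intermediate
5 | methoxy epoxide, methyl (1S,5R,6S)-5-methoxy-7-oxabicyclo[4.1.0]hept-3-ene-3-carboxylate | COC(=O)C1=C[C@@H](OC)[C@H]2O[C@H]2C1 | intermediate
6 | hydroxy selenide: methyl ester on C3, C2=C3, C1-OMe α, C6-OH α, C5-SePh β | COC(=O)C1=C[C@@H](OC)[C@@H](O)[C@H]([Se]c2ccccc2)C1 | intermediate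
7 | silyl ether selenide: as 6 with C6-OTBS | COC(=O)C1=C[C@@H](OC)[C@@H](O[Si](C)(C)C(C)(C)C)[C@H]([Se]c2ccccc2)C1 | intermediate
8 | selenoxide of 7 (both configurations at selenium) | COC(=O)C1=C[C@@H](OC)[C@@H](O[Si](C)(C)C(C)(C)C)[C@H]([Se](=O)c2ccccc2)C1 | intermediate (not isolated)
9 | dienoate: methyl ester on C3, C2=C3 and C4=C5, C1-OMe α, C6-OTBS α | COC(=O)C1=C[C@@H](OC)[C@@H](O[Si](C)(C)C(C)(C)C)C=C1 | intermediate
10 | cyclic osmate ester: OsO2 diolate bridging the β oxygens on C4 and C5 of the ring of 9 | COC(=O)C1=C[C@@H](OC)[C@@H](O[Si](C)(C)C(C)(C)C)[C@@H]2O[Os](=O)(=O)O[C@H]12 | intermediate (not isolated)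
11 | diol ester: methyl ester on C3, C2=C3, C4-OH β, C5-OH β, C6-OTBS α, C1-OMe α | COC(=O)C1=C[C@@H](OC)[C@@H](O[Si](C)(C)C(C)(C)C)[C@H](O)[C@@H]1O | intermediate
12 | enal: as 11 with CHO in place of CO2Me | O=CC1=C[C@@H](OC)[C@@H](O[Si](C)(C)C(C)(C)C)[C@H](O)[C@@H]1O | intermediate (not isolated)
13 | triol: as 11 with CH2OH (C7) in place of CO2Me | OCC1=C[C@@H](OC)[C@@H](O[Si](C)(C)C(C)(C)C)[C@H](O)[C@@H]1O | intermediate
14 | benzoyl chloride | O=C(Cl)c1ccccc1 | starting material
15 | C7 monobenzoate of 13 | O=C(OCC1=C[C@@H](OC)[C@@H](O[Si](C)(C)C(C)(C)C)[C@H](O)[C@@H]1O)c1ccccc1 | intermediate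
16 | borinate complex: diphenylborinate of the C4,C5-diol of 15, diisopropylethylammonium salt | CC[NH+](C(C)C)C(C)C.O=C(OCC1=C[C@@H](OC)[C@@H](O[Si](C)(C)C(C)(C)C)[C@@H]2O[B-](c3ccccc3)(c3ccccc3)O[C@H]12)c1ccccc1 | intermediate (not isolated)
17 | C5,C7-dibenzoate with C6-OTBS and free C4-OH | O=C(OCC1=C[C@@H](OC)[C@@H](O[Si](C)(C)C(C)(C)C)[C@H](OC(=O)c2ccccc2)[C@@H]1O)c1ccccc1 | intermediate
18 | CNP0349013.4, [(3R,4R,5R,6R)-5-(benzoyloxy)-4,6-dihydroxy-3-methoxycyclohex-1-en-1-yl]methyl benzoate | CO[C@@H]1C=C(COC(=O)c2ccccc2)[C@@H](O)[C@@H](OC(=O)c2ccccc2)[C@@H]1O | target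

Total step count: 11. Longest linear sequence: 11 steps (1 to 18); benzoyl chloride 14 is the only other purchased building block.

Steps most likely to fail

Step 10. The regiochemistry of the second benzoylation may leak: the equatorial C5-OH sits next to the bulky silyl ether, so acylation of the C4-OH or double acylation could compete. The fallback sets out from triol 13 and removes the competition by protection. tBu2Si(OTf)2 and 2,6-lutidine should bridge the 1,3-related C4-OH and C7-OH as the six-membered di-tert-butylsilylene F1. The only remaining hydroxyl is then benzoylated (BzCl, DMAP, pyridine) to the C5 benzoate F2. HF·pyridine removes both silicon groups to give the C5-monobenzoate triol F3. Selective benzoylation of the primary C7-OH (BzCl, 2,4,6-collidine, −78 °C) comes back to the route at target 18.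

Step 6. The selenoxide next to the bulky silyl ether may eliminate slowly or in the wrong direction, leaving the dienoate exposed to oxidant and to aromatisation by loss of methanol or silanol. The fallback sets out from hydroxy selenide 6 and reverses the order of protection and elimination. Oxidation (H2O2, pyridine) gives the hydroxy selenoxide F4, which eliminates away from the carbinol carbon, the most reliable case of this elimination, to the dienol F5. Silylation at −78 °C (TBSOTf, 2,6-lutidine) comes back to the route at dienoate 9.

Step 3. The O-alkylation may be sluggish, so that the epoxy alcohol stays in contact with silver ion and iodide for long periods and the epoxide opens. The fallback sets out from methyl shikimate 2 and methylates before any epoxide exists. Butane-2,3-dione, HC(OMe)3 and camphorsulfonic acid in refluxing MeOH should protect the trans C5,C6-diol selectively as the butane-2,3-diacetal F6, leaving only the C1-OH free. Methylation (MeI, Ag2O, forcing conditions) gives the methyl ether F7, and aqueous trifluoroacetic acid releases the C1-O-methyl diol F8. The Mitsunobu closure (PPh3, DIAD), through the C5 alkoxyphosphonium salt F9, comes back to the route at methoxy epoxide 5.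

The osmylation of step 7 is judged less exposed than these three, because the reaction type, the site selectivity and the facial selectivity are established on closely related dienoates.

Further compounds
F1 | step 10 | C4,C7-O-di-tert-butylsilylene of triol 13 (C5-OH free, C6-OTBS) | CC(C)(C)[Si]1(C(C)(C)C)OCC2=C[C@@H](OC)[C@@H](O[Si](C)(C)C(C)(C)C)[C@H](O)[C@@H]2O1
F2 | step 10 | C5 benzoate of F1 | CC(C)(C)[Si]1(C(C)(C)C)OCC2=C[C@@H](OC)[C@@H](O[Si](C)(C)C(C)(C)C)[C@H](OC(=O)c3ccccc3)[C@@H]2O1
F3 | step 10 | C5-monobenzoate triol (C4-OH, C6-OH, C7-OH free) | OCC1=C[C@@H](OC)[C@@H](O)[C@H](OC(=O)c2ccccc2)[C@@H]1O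
F4 | step 6 | hydroxy selenoxide (selenoxide of 6) | COC(=O)C1=C[C@@H](OC)[C@@H](O)[C@H]([Se](=O)c2ccccc2)C1
F5 | step 6 | dienol (dienoate with free C6-OH) | COC(=O)C1=C[C@@H](OC)[C@@H](O)C=C1
F6 | step 3 | butane-2,3-diacetal of methyl shikimate on the C5,C6-diol (C1-OH free) | COC(=O)C1=C[C@@H](O)[C@H]2O[C@@](OC)(C)[C@](OC)(C)O[C@@H]2C1
F7 | step 3 | C1 methyl ether of F6 | COC(=O)C1=C[C@@H](OC)[C@H]2O[C@@](OC)(C)[C@](OC)(C)O[C@@H]2C1
F8 | step 3 | C1-O-methyl ether of methyl shikimate (free trans C5,C6-diol) | COC(=O)C1=C[C@@H](OC)[C@@H](O)[C@H](O)C1
F9 | step 3 | C5 alkoxyphosphonium salt of F8 | COC(=O)C1=C[C@@H](OC)[C@@H](O)[C@H](O[P+](c2ccccc2)(c2ccccc2)c2ccccc2)C1.CC(C)OC(=O)N[N-]C(=O)OC(C)C
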